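Watch Q.

J 26 mM; Q 3.00 equiv; time 8.0 h

    G ⇌ E.Q, rate k1*(cs1 - [E.Q]) while solid is left; crystals form when [E.Q] > cs1 (cs1 = 11 mM, k1 = 4.85 min⁻¹)
    E.Q ⇌ X (K2 = 1.46, k2 = 0.0205 min⁻¹)
    J ⇌ E, rate k3*(cs3 - [E]) while solid is left; crystals form when [E] > cs3 (cs3 = 9.5 mM, k3 = 0.211 min⁻¹)
    2 Q → Q2 (k4 = 0.116 L mol⁻¹ min⁻¹)
    E + Q → E.Q (k5 = 0.268 L mol⁻¹ min⁻¹)

- what is said of E.Q includes G
- a step written with two of one species runs at k times the square of its concentration and takes two of it each time
- J, G is a solid; its amount is given per volume of the solution
- at the start none of J is in solution
- E means what is dissolved; the solid is not counted in it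
- run time (flask): 8.0 h

- amount of E.Q and G together at 8.0 h, in percent of the J charged
- concentration of E in solution at 8.0 h, in percent of saturation

In this flask solid J feeds dissolved E, E couples with Q to give E.Q, E.Q passes reversibly into X, and Q also dimerises. I count in charges of J: q is the Q left and F the share of J that has coupled.

In the first minutes dissolved E climbs towards saturation with half-time 3.29 min, shorter than the 0.55 h that E lasts against coupling with Q as charged. So E fills to saturation, 36.5 % of the J charge, and I freeze it there.

Coupling then removes Q in pseudo-first-order fashion, with constant 0.153 h⁻¹. Dimerisation removes it in proportion to the square of q, so I compare the two through the crossover 0.422, the level of Q, in J charges, at which dimerisation and coupling consume Q equally fast. With E frozen and q at its charged 3.00, dimerisation takes 7.11 times as much Q as coupling. Integrating, q/(q + w) decays exponentially with that constant, while F equals w times the logarithm of (starting q + w)/(q + w).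

In the middle, I reckon the solid ends when F reaches 63.5 %, with q at 0.339, already below w, and my reckoning puts that moment at 4.43 h. After that E falls, so keeping it frozen overstates F, and I accept this.

At 8.0 h the ratio q/(q + w) is 0.258, so I get q = 0.147 and F = 75.7 %. E.Q and X relax in 0.334 h, short against the run, so E.Q holds the fraction 1/(1 + K) of F, with K = 1.46. That gives y = 30.8 % and, from the E remaining, sat = 66.4 %. My E.Q stands at 72.8 % of its saturation, so I expect no G.

The forecast says 30 % (26 % to 34 %) and 77 % (68 % to 86 %), a range for E that lies above my figure, reasoning that "Q is lost mostly to its own dimerisation while E sits near saturation".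

The flask gives y = 29.2 % and sat = 81.3 %, so E stands above my 66.4 %. At 4.00 h E still stood at 98.7 % of saturation. With w = 0.422, my q at 8.0 h is 4.90 % of the Q charged, and this flask kept 5.1 %. The neighbour with 5.10 equiv of Q has the same w, and the same reckoning leaves 3.09 % of its Q; that flask kept 3.8 %.

The rate constants are those of an exercise; the result is computed.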